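**Retrosynthetic overview**

1. Cyclohexene locants: C1 (bears the 4-methylpent-3-enyl chain), C2 (=CH), C3 (bears the flavanone), C4 (bears the aroyl group), C5 (bears the 2,4-dioxygenated aryl), C6 (CH2). The target is the all-trans isomer and is released from its heptakis-MOM ether 25 by global deprotection.
2. 25 ⇐ vinylcyclobutane 23 (ring atoms C1, C4, C5, C6; vinyl group = C2, C3) + (2S)-6-iodoflavanone 9: Heck arylation at C3, then ring expansion from four to six members by C1–C4 heterolysis and C3–C4 closure.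
3. Enabling feature: the C3–C4 bond joins a carbon that is allylic and benzylic to the 5,7-dioxygenated ring A of the flavanone (cation-stabilising) to the carbon α to the aryl ketone (enolate-stabilising). C1 is olefinic in the product, so C1 and C4 may be stereorandom in the precursor and only C5 must be preset.
4. 23 ⇐ myrcene 15 (gives C1, C2, C3, C6 and the side chain) by dichloroketene [2+2]; the cyclobutanone carbonyl carbon becomes C5 through aldol/aryllithium addition, oxidation, dehydration and asymmetric copper hydride reduction. 9 ⇐ phloroacetophenone 3 + aldehyde 2 by Claisen–Schmidt/oxa-Michael closure, kinetic resolution and C6 iodination.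
5. Order of ring formation: pyranone ring of the flavanone (step 3), cyclobutane (step 10), cyclohexene (step 16, from the cyclobutane).

Key step: step 16

Assumption: the catalyst antipodes named in steps 4 and 15 are those expected to leave the (2S)-flavanone and to give the (S)-configured C5; if a model run shows the opposite sense, the mirror-image catalyst is used.

**Route**

Step 1
Reactants: 1 2,4-dihydroxybenzaldehyde
Product: 2 2,4-bis(methoxymethoxy)benzaldehyde
Conditions: MOMCl, iPr2NEt, CH2Cl2, 0 °C → 40 °C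
Reagents that add atoms: chloromethyl methyl ether (MOMCl), COCCl
Why: Double O-alkylation of the phenols with MOMCl under amine base (Williamson-type ether synthesis) should proceed cleanly, the chelated 2-hydroxyl needing gentle heating, and no stereocentre is formed.

Step 2
Reactants: 3 1-(2,4,6-trihydroxyphenyl)ethan-1-one
Product: 4 1-[2,6-dihydroxy-4-(methoxymethoxy)phenyl]ethan-1-one
Conditions: MOMCl (1 equiv), iPr2NEt, CH2Cl2/THF, −10 °C → rt
Reagents that add atoms: chloromethyl methyl ether (MOMCl), COCCl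
Why: Chemoselective Williamson-type MOM ether formation should occur at the 4-hydroxyl, the only phenol of 3 that is not hydrogen-bonded to the acetyl group and the most acidic one, when one equivalent of MOMCl is used at low temperature; no stereocentre is formed.

Step 3
Reactants: 4 1-[2,6-dihydroxy-4-(methoxymethoxy)phenyl]ethan-1-one; 2 2,4-bis(methoxymethoxy)benzaldehyde
Product: 6 racemic 2-[2,4-bis(methoxymethoxy)phenyl]-5-hydroxy-7-(methoxymethoxy)chroman-4-one, via chalcone 5 (not isolated)
Conditions: KOH, EtOH/H2O, rt; then AcOH to pH 6, NaOAc, EtOH, reflux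
Reagents that add atoms: none
Why: Claisen–Schmidt condensation gives the (E)-chalcone 5 and buffered heating closes the pyranone ring by 6-endo-trig oxa-Michael addition of one of the two equivalent ortho-hydroxyls, which forms C2 as a racemate and leaves the second hydroxyl as the chelated 5-OH.

Step 4
Reactants: 6 racemic 2-[2,4-bis(methoxymethoxy)phenyl]-5-hydroxy-7-(methoxymethoxy)chroman-4-one
Product: 7 (2S)-2-[2,4-bis(methoxymethoxy)phenyl]-5-hydroxy-7-(methoxymethoxy)chroman-4-one
Conditions: RuCl(p-cymene)[(R,R)-TsDPEN] (1 mol%), HCO2H/Et3N (5:2), EtOAc, rt, stopped near half conversion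
Reagents that add atoms: none
Why: Noyori-type asymmetric transfer hydrogenation run as a kinetic resolution should reduce the (2R)-flavanone faster to the cis-flavan-4-ol, so that the unreacted ketone is the (2S)-enantiomer 7, separated by chromatography.

Step 5
Reactants: 7 (2S)-2-[2,4-bis(methoxymethoxy)phenyl]-5-hydroxy-7-(methoxymethoxy)chroman-4-one
Product: 8 (2S)-2-[2,4-bis(methoxymethoxy)phenyl]-5-hydroxy-6-iodo-7-(methoxymethoxy)chroman-4-one
Conditions: BnMe3N·ICl2, CaCO3, CH2Cl2/MeOH, rt
Reagents that add atoms: benzyltrimethylammonium dichloroiodate, C[N+](C)(C)Cc1ccccc1.Cl[I-]Cl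
Why: Electrophilic aromatic iodination with a dichloroiodate salt under carbonate buffering is specific for phenolic rings and, in 5-hydroxy-7-alkoxy flavonoids, goes ortho to the chelated hydroxyl at C6, so the ether-protected ring B and C8 should stay untouched; C2 is not affected.

Step 6
Reactants: 8 (2S)-2-[2,4-bis(methoxymethoxy)phenyl]-5-hydroxy-6-iodo-7-(methoxymethoxy)chroman-4-one
Product: 9 (2S)-2-[2,4-bis(methoxymethoxy)phenyl]-6-iodo-5,7-bis(methoxymethoxy)chroman-4-one
Conditions: MOMCl, iPr2NEt, n-Bu4NI (cat.), CH2Cl2, 40 °C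
Reagents that add atoms: chloromethyl methyl ether (MOMCl), COCCl
Why: Williamson-type MOM protection of the hindered, chelated 5-hydroxyl under mild amine base removes the free phenol that could trap the allyl cation of step 16 as a chromene, without opening the flavanone ring.

Step 7
Reactants: 10 4-hydroxybenzaldehyde
Product: 11 4-hydroxy-3-(3-methylbut-2-en-1-yl)benzaldehyde
Conditions: prenyl bromide, aq. KOH, rt
Reagents that add atoms: 1-bromo-3-methylbut-2-ene (prenyl bromide), CC(C)=CCBr
Why: ortho-C-Prenylation of the phenoxide in water (Friedel–Crafts-type C-alkylation of an ambident phenolate) is a known direct entry to this aldehyde, the O-prenyl ether being the main by-product to remove.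

Step 8
Reactants: 11 4-hydroxy-3-(3-methylbut-2-en-1-yl)benzaldehyde
Product: 12 4-(methoxymethoxy)-3-(3-methylbut-2-en-1-yl)benzaldehyde
Conditions: MOMCl, iPr2NEt, CH2Cl2, 0 °C → rt
Reagents that add atoms: chloromethyl methyl ether (MOMCl), COCCl
Why: Williamson-type MOM ether formation of the single phenol should be clean and masks the acidic proton for the organolithium chemistry of step 12.

Step 9
Reactants: 13 4-bromobenzene-1,3-diol
Product: 14 1-bromo-2,4-bis(methoxymethoxy)benzene
Conditions: MOMCl, iPr2NEt, CH2Cl2, 0 °C → rt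
Reagents that add atoms: chloromethyl methyl ether (MOMCl), COCCl
Why: Double Williamson-type MOM ether formation gives the aryl bromide needed for bromine–lithium exchange, the ortho MOM group later stabilising the aryllithium by chelation.

Step 10
Reactants: 15 myrcene (7-methyl-3-methylideneocta-1,6-diene)
Product: 16 racemic 2,2-dichloro-3-ethenyl-3-(4-methylpent-3-en-1-yl)cyclobutan-1-one
Conditions: Cl3CCOCl (slow addition), Zn/Cu couple, POCl3, Et2O, 0 °C → rt
Reagents that add atoms: trichloroacetyl chloride, ClC(=O)C(Cl)(Cl)Cl (source of dichloroketene, ClC(Cl)=C=O)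
Why: Ketene–alkene [2+2] cycloaddition of dichloroketene generated in the flask: the electrophilic ketene carbon bonds to the methylene terminus of the 1,1-disubstituted diene double bond (the site with the best tertiary allylic cation character, as with isoprene), which places the quaternary carbon between CH2 and CCl2; the stereocentre formed is racemic and disappears in step 11.

Step 11
Reactants: 16 racemic 2,2-dichloro-3-ethenyl-3-(4-methylpent-3-en-1-yl)cyclobutan-1-one
Product: 17 3-ethenyl-3-(4-methylpent-3-en-1-yl)cyclobutan-1-one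
Conditions: Zn dust, AcOH, rt → 50 °C
Reagents that add atoms: none
Why: Zinc-mediated reductive dechlorination of the α,α-dichloroketone through its zinc enolate is standard and leaves the alkenes alone; 17 is achiral, so its two α-methylenes are equivalent.

Step 12
Reactants: 17 3-ethenyl-3-(4-methylpent-3-en-1-yl)cyclobutan-1-one; 12 4-(methoxymethoxy)-3-(3-methylbut-2-en-1-yl)benzaldehyde; 14 1-bromo-2,4-bis(methoxymethoxy)benzene
Product: 20 1-[2,4-bis(methoxymethoxy)phenyl]-3-ethenyl-2-{hydroxy[4-(methoxymethoxy)-3-(3-methylbut-2-en-1-yl)phenyl]methyl}-3-(4-methylpent-3-en-1-yl)cyclobutan-1-ol (mixture of racemic diastereomers), via lithium aldolate 18 (not isolated), via aryllithium 19 (not isolated)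
Conditions: LiN(iPr)2, THF, −78 °C; 12; then 19 (from 14, n-BuLi, THF, −78 °C); H2O
Reagents that add atoms: none
Why: Directed aldol addition of the lithium enolate of 17 to aldehyde 12 followed by 1,2-addition of aryllithium 19 (bromine–lithium exchange) to the strained cyclobutanone carbonyl of aldolate 18 joins three components; 20 forms as a mixture of racemic diastereomers, which is harmless because every stereocentre of 20 is erased or reset in steps 13–16.

Step 13
Reactants: 20 1-[2,4-bis(methoxymethoxy)phenyl]-3-ethenyl-2-{hydroxy[4-(methoxymethoxy)-3-(3-methylbut-2-en-1-yl)phenyl]methyl}-3-(4-methylpent-3-en-1-yl)cyclobutan-1-ol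
Product: 21 {2-[2,4-bis(methoxymethoxy)phenyl]-4-ethenyl-2-hydroxy-4-(4-methylpent-3-en-1-yl)cyclobutyl}[4-(methoxymethoxy)-3-(3-methylbut-2-en-1-yl)phenyl]methanone (mixture of racemic diastereomers)
Conditions: Dess–Martin periodinane, pyridine, CH2Cl2, 0 °C → rt
Reagents that add atoms: none
Why: Dess–Martin oxidation converts the secondary benzylic alcohol into the aryl ketone while the tertiary alcohol cannot react, and the carbinol stereocentre is thereby removed.

Step 14
Reactants: 21 {2-[2,4-bis(methoxymethoxy)phenyl]-4-ethenyl-2-hydroxy-4-(4-methylpent-3-en-1-yl)cyclobutyl}[4-(methoxymethoxy)-3-(3-methylbut-2-en-1-yl)phenyl]methanone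
Product: 22 {2-[2,4-bis(methoxymethoxy)phenyl]-4-ethenyl-4-(4-methylpent-3-en-1-yl)cyclobut-1-en-1-yl}[4-(methoxymethoxy)-3-(3-methylbut-2-en-1-yl)phenyl]methanone (racemic at the quaternary carbon)
Conditions: methyl N-(triethylammoniosulfonyl)carbamate (Burgess reagent), THF, 50 °C
Reagents that add atoms: none
Why: Burgess dehydration of the tertiary benzylic β-hydroxy ketone (elimination through the sulfamate ester, assisted by the acidic α-hydrogen) should give the conjugated tetrasubstituted cyclobutenyl ketone, removing the stereocentres at the two ring carbons involved.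

Step 15
Reactants: 22 {2-[2,4-bis(methoxymethoxy)phenyl]-4-ethenyl-4-(4-methylpent-3-en-1-yl)cyclobut-1-en-1-yl}[4-(methoxymethoxy)-3-(3-methylbut-2-en-1-yl)phenyl]methanone
Product: 23 {(2S)-2-[2,4-bis(methoxymethoxy)phenyl]-4-ethenyl-4-(4-methylpent-3-en-1-yl)cyclobutyl}[4-(methoxymethoxy)-3-(3-methylbut-2-en-1-yl)phenyl]methanone (cyclobutyl C2 = later C5; mixture of epimers at cyclobutyl C1 and C4)
Conditions: Cu(OAc)2 (5 mol%), (R)-DTBM-SEGPHOS (5.5 mol%), (EtO)2MeSiH, t-BuOH, toluene, 0 °C → rt
Reagents that add atoms: none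
Why: Copper hydride-catalysed asymmetric conjugate reduction: the ligand-bound copper hydride adds hydride to one enantioface of the β-carbon and tert-butanol protonates the copper enolate, so the (S)-configured aryl-bearing carbon (later C5) is set by the catalyst, while the epimers at the quaternary and the α-carbon need not be controlled because both centres are planarised in step 16.

Step 16
Reactants: 23 {(2S)-2-[2,4-bis(methoxymethoxy)phenyl]-4-ethenyl-4-(4-methylpent-3-en-1-yl)cyclobutyl}[4-(methoxymethoxy)-3-(3-methylbut-2-en-1-yl)phenyl]methanone; 9 (2S)-2-[2,4-bis(methoxymethoxy)phenyl]-6-iodo-5,7-bis(methoxymethoxy)chroman-4-one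
Product: 25 (2S)-2-[2,4-bis(methoxymethoxy)phenyl]-6-{(1R,5S,6R)-5-[2,4-bis(methoxymethoxy)phenyl]-6-[4-(methoxymethoxy)-3-(3-methylbut-2-en-1-yl)benzoyl]-3-(4-methylpent-3-en-1-yl)cyclohex-2-en-1-yl}-5,7-bis(methoxymethoxy)chroman-4-one, via styrylcyclobutane 24 (not isolated)
Conditions: Pd(OAc)2 (5 mol%), P(o-tol)3 (12 mol%), Ag2CO3, toluene, 60 °C; filter through Celite, evaporate; then Sc(OTf)3 (20 mol%), CH2Cl2, −40 → 0 °C
Reagents that add atoms: none
Why: Proposed new method: the first stage is an ordinary Heck reaction (oxidative addition of 9 to zerovalent palladium, syn-carbopalladation of the vinyl group, syn-β-hydride elimination, for which the quaternary C1 leaves only the benzylic hydrogen, so the (E)-styryl compound 24 should form), and the new element is the Lewis-acid-triggered [1,3] shift of this push–pull vinylcyclobutane. Sc(OTf)3 bound to the aryl ketone should heterolyse the strained C1–C4 bond to a scandium enolate and an allyl cation delocalised over C1–C2–C3 and into ring A, and the enolate carbon C4 then attacks C3 in a 6-(enolexo)-endo-trig closure, so that the four-membered ring becomes the cyclohexene. The closest known reaction types are the Lewis-acid opening of donor–acceptor cyclobutanes to 1,4-zwitterions used in their formal [4+2] annulations, the vinylcyclopropane-to-cyclopentene rearrangement of donor–acceptor cyclopropanes, and the thermal, alkoxide-accelerated and radical-cation vinylcyclobutane-to-cyclohexene rearrangements. C1 and C4 are planar in the zwitterion, so only C5 carries stereochemical information: in a chair-like ion-pair transition state the C5 aryl group, the C4 aroyl group and the (E)-placed flavanone at C3 all sit pseudo-equatorial, which should give the all-trans (3R,4R,5S) product, and C4 can in addition equilibrate to trans through its enol. The step needs C-attack at C3 in preference to return to C1, O-attack or proton loss, and no cleavage of C5–C6; return to C1 and O-attack (which gives an allyl vinyl ether that can still reach the product by a Claisen-type shift) are reversible, while low temperature and the intramolecular six-ring closure are relied on to suppress elimination and cycloreversion.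

Step 17
Reactants: 25 (2S)-2-[2,4-bis(methoxymethoxy)phenyl]-6-{(1R,5S,6R)-5-[2,4-bis(methoxymethoxy)phenyl]-6-[4-(methoxymethoxy)-3-(3-methylbut-2-en-1-yl)benzoyl]-3-(4-methylpent-3-en-1-yl)cyclohex-2-en-1-yl}-5,7-bis(methoxymethoxy)chroman-4-one
Product: 27 (2S)-2-(2,4-dihydroxyphenyl)-5,7-dihydroxy-6-{(1R,5S,6R)-5-(2,4-dihydroxyphenyl)-6-[4-hydroxy-3-(3-methylbut-2-en-1-yl)benzoyl]-3-(4-methylpent-3-en-1-yl)cyclohex-2-en-1-yl}chroman-4-one (CNP0235243.2), via heptakis(trimethylsilyl) ether 26 (not isolated)
Conditions: TMSOTf, 2,2'-bipyridyl, CH2Cl2, 0 °C → rt; then H2O, rt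
Reagents that add atoms: none
Why: Aromatic MOM ethers are cleaved under nearly neutral conditions by TMSOTf/2,2'-bipyridyl (acetal exchange to the aryl silyl ethers 26) and aqueous hydrolysis, which should spare the acid-sensitive prenyl-type alkenes, the cyclohexene and the C2 centre of the flavanone; no stereocentre is touched.

**Compound list**

1 | 2,4-dihydroxybenzaldehyde | O=Cc1ccc(O)cc1O | starting material
2 | 2,4-bis(methoxymethoxy)benzaldehyde | O=Cc1ccc(OCOC)cc1OCOC | intermediate
3 | 1-(2,4,6-trihydroxyphenyl)ethan-1-one | CC(=O)c1c(O)cc(O)cc1O | starting material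
4 | 1-[2,6-dihydroxy-4-(methoxymethoxy)phenyl]ethan-1-one | CC(=O)c1c(O)cc(OCOC)cc1O | intermediate
5 | (E)-3-[2,4-bis(methoxymethoxy)phenyl]-1-[2,6-dihydroxy-4-(methoxymethoxy)phenyl]prop-2-en-1-one (chalcone) | O=C(/C=C/c1ccc(OCOC)cc1OCOC)c1c(O)cc(OCOC)cc1O | intermediate
6 | racemic 2-[2,4-bis(methoxymethoxy)phenyl]-5-hydroxy-7-(methoxymethoxy)chroman-4-one | Oc1cc(OCOC)cc2c1C(=O)CC(c1ccc(OCOC)cc1OCOC)O2 | intermediate
7 | (2S)-2-[2,4-bis(methoxymethoxy)phenyl]-5-hydroxy-7-(methoxymethoxy)chroman-4-one | Oc1cc(OCOC)cc2c1C(=O)C[C@@H](c1ccc(OCOC)cc1OCOC)O2 | intermediate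
8 | (2S)-2-[2,4-bis(methoxymethoxy)phenyl]-5-hydroxy-6-iodo-7-(methoxymethoxy)chroman-4-one | Oc1c(I)c(OCOC)cc2c1C(=O)C[C@@H](c1ccc(OCOC)cc1OCOC)O2 | intermediate
9 | (2S)-2-[2,4-bis(methoxymethoxy)phenyl]-6-iodo-5,7-bis(methoxymethoxy)chroman-4-one | COCOc1c(I)c(OCOC)cc2c1C(=O)C[C@@H](c1ccc(OCOC)cc1OCOC)O2 | intermediate
10 | 4-hydroxybenzaldehyde | O=Cc1ccc(O)cc1 | starting material
11 | 4-hydroxy-3-(3-methylbut-2-en-1-yl)benzaldehyde | O=Cc1ccc(O)c(CC=C(C)C)c1 | intermediate
12 | 4-(methoxymethoxy)-3-(3-methylbut-2-en-1-yl)benzaldehyde | O=Cc1ccc(OCOC)c(CC=C(C)C)c1 | intermediate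
13 | 4-bromobenzene-1,3-diol | Oc1ccc(Br)c(O)c1 | starting material
14 | 1-bromo-2,4-bis(methoxymethoxy)benzene | Brc1ccc(OCOC)cc1OCOC | intermediate
15 | myrcene (7-methyl-3-methylideneocta-1,6-diene) | C=CC(=C)CCC=C(C)C | starting material
16 | racemic 2,2-dichloro-3-ethenyl-3-(4-methylpent-3-en-1-yl)cyclobutan-1-one | O=C1CC(CCC=C(C)C)(C=C)C1(Cl)Cl | intermediate
17 | 3-ethenyl-3-(4-methylpent-3-en-1-yl)cyclobutan-1-one (achiral) | O=C1CC(CCC=C(C)C)(C=C)C1 | intermediate
18 | lithium [2-ethenyl-2-(4-methylpent-3-en-1-yl)-4-oxocyclobutyl][4-(methoxymethoxy)-3-(3-methylbut-2-en-1-yl)phenyl]methanolate (aldolate, mixture of racemic diastereomers) | [Li+].[O-]C(c1ccc(OCOC)c(CC=C(C)C)c1)C1C(=O)CC1(CCC=C(C)C)C=C | intermediate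
19 | [2,4-bis(methoxymethoxy)phenyl]lithium | [Li]c1ccc(OCOC)cc1OCOC | intermediate
20 | 1-[2,4-bis(methoxymethoxy)phenyl]-3-ethenyl-2-{hydroxy[4-(methoxymethoxy)-3-(3-methylbut-2-en-1-yl)phenyl]methyl}-3-(4-methylpent-3-en-1-yl)cyclobutan-1-ol (mixture of racemic diastereomers) | OC(c1ccc(OCOC)c(CC=C(C)C)c1)C1C(O)(c2ccc(OCOC)cc2OCOC)CC1(CCC=C(C)C)C=C | intermediate
21 | {2-[2,4-bis(methoxymethoxy)phenyl]-4-ethenyl-2-hydroxy-4-(4-methylpent-3-en-1-yl)cyclobutyl}[4-(methoxymethoxy)-3-(3-methylbut-2-en-1-yl)phenyl]methanone (mixture of racemic diastereomers) | O=C(c1ccc(OCOC)c(CC=C(C)C)c1)C1C(O)(c2ccc(OCOC)cc2OCOC)CC1(CCC=C(C)C)C=C | intermediate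
22 | {2-[2,4-bis(methoxymethoxy)phenyl]-4-ethenyl-4-(4-methylpent-3-en-1-yl)cyclobut-1-en-1-yl}[4-(methoxymethoxy)-3-(3-methylbut-2-en-1-yl)phenyl]methanone (racemic at the quaternary carbon) | O=C(c1ccc(OCOC)c(CC=C(C)C)c1)C1=C(c2ccc(OCOC)cc2OCOC)CC1(CCC=C(C)C)C=C | intermediate
23 | {(2S)-2-[2,4-bis(methoxymethoxy)phenyl]-4-ethenyl-4-(4-methylpent-3-en-1-yl)cyclobutyl}[4-(methoxymethoxy)-3-(3-methylbut-2-en-1-yl)phenyl]methanone (epimers at cyclobutyl C1 and C4) | O=C(c1ccc(OCOC)c(CC=C(C)C)c1)C1[C@@H](c2ccc(OCOC)cc2OCOC)CC1(CCC=C(C)C)C=C | intermediate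
24 | {(2S)-2-[2,4-bis(methoxymethoxy)phenyl]-4-[(E)-2-{(2S)-2-[2,4-bis(methoxymethoxy)phenyl]-5,7-bis(methoxymethoxy)-4-oxochroman-6-yl}ethenyl]-4-(4-methylpent-3-en-1-yl)cyclobutyl}[4-(methoxymethoxy)-3-(3-methylbut-2-en-1-yl)phenyl]methanone (epimers at cyclobutyl C1 and C4) | O=C(c1ccc(OCOC)c(CC=C(C)C)c1)C1[C@@H](c2ccc(OCOC)cc2OCOC)CC1(CCC=C(C)C)/C=C/c1c(OCOC)cc2c(c1OCOC)C(=O)C[C@@H](c1ccc(OCOC)cc1OCOC)O2 | intermediate
25 | (2S)-2-[2,4-bis(methoxymethoxy)phenyl]-6-{(1R,5S,6R)-5-[2,4-bis(methoxymethoxy)phenyl]-6-[4-(methoxymethoxy)-3-(3-methylbut-2-en-1-yl)benzoyl]-3-(4-methylpent-3-en-1-yl)cyclohex-2-en-1-yl}-5,7-bis(methoxymethoxy)chroman-4-one | CC(C)=CCCC1=C[C@@H](c2c(OCOC)cc3c(c2OCOC)C(=O)C[C@@H](c2ccc(OCOC)cc2OCOC)O3)[C@H](C(=O)c2ccc(OCOC)c(CC=C(C)C)c2)[C@@H](c2ccc(OCOC)cc2OCOC)C1 | intermediate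
26 | heptakis(trimethylsilyl) ether of 27 (all seven phenols as OSiMe3; same configuration as 25) | CC(C)=CCCC1=C[C@@H](c2c(O[Si](C)(C)C)cc3c(c2O[Si](C)(C)C)C(=O)C[C@@H](c2ccc(O[Si](C)(C)C)cc2O[Si](C)(C)C)O3)[C@H](C(=O)c2ccc(O[Si](C)(C)C)c(CC=C(C)C)c2)[C@@H](c2ccc(O[Si](C)(C)C)cc2O[Si](C)(C)C)C1 | intermediate
27 | (2S)-2-(2,4-dihydroxyphenyl)-5,7-dihydroxy-6-{(1R,5S,6R)-5-(2,4-dihydroxyphenyl)-6-[4-hydroxy-3-(3-methylbut-2-en-1-yl)benzoyl]-3-(4-methylpent-3-en-1-yl)cyclohex-2-en-1-yl}chroman-4-one (CNP0235243.2) | CC(C)=CCCC1=C[C@@H](c2c(O)cc3c(c2O)C(=O)C[C@@H](c2ccc(O)cc2O)O3)[C@H](C(=O)c2ccc(O)c(CC=C(C)C)c2)[C@@H](c2ccc(O)cc2O)C1 | target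

**Step count and risks**

Total step count: 17. Longest linear sequence: 8 steps (steps 10–17 from myrcene 15; equally steps 7, 8 and 12–17 from 10).

Steps most likely to fail:

1. Step 16 (Proposed new method). In the Heck stage the alkylpalladium intermediate may undergo β-carbon elimination and open the cyclobutane before β-hydride elimination. In the ring-expansion stage the zwitterion may lose a proton to an acyclic triene, be intercepted by the homoprenyl alkene or an ortho MOM oxygen, or fragment across C5–C6 and recombine without control, which would erode the C5 information and the all-trans selectivity. Fallback with known chemistry (intermolecular Diels–Alder route), setting out from 9, 15, 12 and 2 and coming back at 25: Heck coupling of 9 with myrcene 15 (Pd(OAc)2, P(o-tol)3, Ag2CO3) at the monosubstituted vinyl terminus should give the flavanone diene F1. Aldehyde 12 is treated with MeMgBr to give the carbinol F2, which is oxidised (Dess–Martin periodinane) to the acetophenone F3 and condensed with aldehyde 2 (KOH, EtOH, Claisen–Schmidt) to the chalcone F4. Heating F1 with F4 (toluene, sealed tube, about 160 °C) should give the exo and endo Diels–Alder adducts as diastereomers, from which the all-trans isomer 25 is separated by chromatography before step 17.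

2. Step 15. Hydride delivery to the hindered, tetrasubstituted β-carbon may be slow, so that 1,2-reduction of the aryl ketone and poor enantiofacial discrimination compete. Fallback, setting out from 22 and coming back at 25: non-selective conjugate reduction with [(Ph3P)CuH]6 should give the racemic ketone F5, which is carried through step 16 with enantiopure 9. The Heck stage then gives 24 together with the epimeric styrylcyclobutane F6, and the ring expansion gives 25 together with the diastereomeric adduct F7. The two adducts differ in all three cyclohexene centres relative to the fixed (2S)-flavanone centre and are separated by chromatography, so the flavanone serves as the resolving handle.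

3. Step 10. Dichloroketene may add with poor site selectivity (to the trisubstituted alkene or the vinyl group, or twice). Fallback, setting out from 15 and coming back at 17: the keteniminium salt made from N,N-dimethylacetamide, Tf2O and 2,4,6-collidine (1,2-dichloroethane, reflux) is a bulkier cationic ketene equivalent that should discriminate more strongly for the terminal 1,1-disubstituted diene alkene; the [2+2] adduct, the cyclobutaniminium triflate F8, is hydrolysed with aqueous NaHCO3 directly to 17, which also removes the need for step 11.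

Further compounds
F1 | step 16 | (2S)-2-[2,4-bis(methoxymethoxy)phenyl]-5,7-bis(methoxymethoxy)-6-[(1E)-7-methyl-3-methylideneocta-1,6-dien-1-yl]chroman-4-one | C=C(CCC=C(C)C)/C=C/c1c(OCOC)cc2c(c1OCOC)C(=O)C[C@@H](c1ccc(OCOC)cc1OCOC)O2
F2 | step 16 | racemic 1-[4-(methoxymethoxy)-3-(3-methylbut-2-en-1-yl)phenyl]ethan-1-ol | CC(O)c1ccc(OCOC)c(CC=C(C)C)c1
F3 | step 16 | 1-[4-(methoxymethoxy)-3-(3-methylbut-2-en-1-yl)phenyl]ethan-1-one | CC(=O)c1ccc(OCOC)c(CC=C(C)C)c1
F4 | step 16 | (E)-3-[2,4-bis(methoxymethoxy)phenyl]-1-[4-(methoxymethoxy)-3-(3-methylbut-2-en-1-yl)phenyl]prop-2-en-1-one | O=C(/C=C/c1ccc(OCOC)cc1OCOC)c1ccc(OCOC)c(CC=C(C)C)c1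
F5 | step 15 | racemic {2-[2,4-bis(methoxymethoxy)phenyl]-4-ethenyl-4-(4-methylpent-3-en-1-yl)cyclobutyl}[4-(methoxymethoxy)-3-(3-methylbut-2-en-1-yl)phenyl]methanone | O=C(c1ccc(OCOC)c(CC=C(C)C)c1)C1C(c2ccc(OCOC)cc2OCOC)CC1(CCC=C(C)C)C=C
F6 | step 15 | {(2R)-2-[2,4-bis(methoxymethoxy)phenyl]-4-[(E)-2-{(2S)-2-[2,4-bis(methoxymethoxy)phenyl]-5,7-bis(methoxymethoxy)-4-oxochroman-6-yl}ethenyl]-4-(4-methylpent-3-en-1-yl)cyclobutyl}[4-(methoxymethoxy)-3-(3-methylbut-2-en-1-yl)phenyl]methanone | O=C(c1ccc(OCOC)c(CC=C(C)C)c1)C1[C@H](c2ccc(OCOC)cc2OCOC)CC1(CCC=C(C)C)/C=C/c1c(OCOC)cc2c(c1OCOC)C(=O)C[C@@H](c1ccc(OCOC)cc1OCOC)O2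
F7 | step 15 | (2S)-2-[2,4-bis(methoxymethoxy)phenyl]-6-{(1S,5R,6S)-5-[2,4-bis(methoxymethoxy)phenyl]-6-[4-(methoxymethoxy)-3-(3-methylbut-2-en-1-yl)benzoyl]-3-(4-methylpent-3-en-1-yl)cyclohex-2-en-1-yl}-5,7-bis(methoxymethoxy)chroman-4-one | CC(C)=CCCC1=C[C@H](c2c(OCOC)cc3c(c2OCOC)C(=O)C[C@@H](c2ccc(OCOC)cc2OCOC)O3)[C@@H](C(=O)c2ccc(OCOC)c(CC=C(C)C)c2)[C@H](c2ccc(OCOC)cc2OCOC)C1
F8 | step 10 | N-[3-ethenyl-3-(4-methylpent-3-en-1-yl)cyclobutylidene]-N-methylmethanaminium trifluoromethanesulfonate | C[N+](C)=C1CC(CCC=C(C)C)(C=C)C1.[O-]S(=O)(=O)C(F)(F)F
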